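## Retrosynthetic overview

1. The last bond made is the furan O–C2 bond of ring B. The ortho oxygen of ring A closes onto the ketone carbon of a 1,4-keto ester, which is carried through the route masked as a 5-substituted 2-methoxyfuran (a latent methyl 4-oxobutanoate). BBr3 frees the phenols and the keto ester in one flask (furan-to-benzofuran ring transposition).
2. The 2-methoxyfuran is joined through its C5 to the benzhydrylic carbon (future C3) by Friedel–Crafts alkylation with a diarylmethanol.
3. The diarylmethanol comes from 2,4-dimethoxy-6-methylbenzaldehyde (ring A; the CHO carbon becomes C3) and the aryllithium of ring C.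
4. The ring C bromide comes from 5-bromo-1,3-dimethoxy-2-methylbenzene by ortho-lithiation and methylation.
5. Ring order: rings A and C are bought as benzenes; ring B (the furan of the benzofuran) is the only ring made and is closed last, through the C–O bond.

Assumption: the target SMILES has no stereocentre and no stereodescriptor, so the achiral constitution as drawn is the target; the ring C–C3 axis is not treated as a fixed stereo element.

## Route

Step 1
Reactants: 1 5-bromo-1,3-dimethoxy-2-methylbenzene
Product: 3 1-bromo-3,5-dimethoxy-2,4-dimethylbenzene, via aryllithium 2 (not isolated)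
Conditions: LiN(iPr)2 (1.15 equiv), THF, −78 °C, 1 h; then MeI (3 equiv), −78 °C → rt
Reagents that add atoms: iodomethane, CI
Why: Directed ortho-metalation followed by alkylation: the two remaining ring C–H positions are equivalent and each sits between Br and OMe, so the amide base removes that proton at −78 °C (too cold for benzyne formation) and MeI methylates the aryllithium to give a single product.

Step 2
Reactants: 3 1-bromo-3,5-dimethoxy-2,4-dimethylbenzene; 4 2,4-dimethoxy-6-methylbenzaldehyde
Product: 6 (2,4-dimethoxy-6-methylphenyl)(3,5-dimethoxy-2,4-dimethylphenyl)methanol (racemic), via aryllithium 5 (not isolated)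
Conditions: n-BuLi (1.05 equiv), THF, −78 °C, 20 min; then 4 (1.0 equiv), −78 → 0 °C; H2O
Reagents that add atoms: none
Why: Bromine–lithium exchange followed by 1,2-addition of the aryllithium to a non-enolisable aldehyde; the carbinol centre forms racemic and is later erased when it becomes sp2 C3.

Step 3
Reactants: 6 (2,4-dimethoxy-6-methylphenyl)(3,5-dimethoxy-2,4-dimethylphenyl)methanol; 7 2-methoxyfuran
Product: 8 2-[(2,4-dimethoxy-6-methylphenyl)(3,5-dimethoxy-2,4-dimethylphenyl)methyl]-5-methoxyfuran (racemic)
Conditions: 7 (3 equiv), Sc(OTf)3 (5 mol%), 4 Å MS, CH2Cl2, −40 → 0 °C; then Et3N; basic alumina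
Reagents that add atoms: none
Why: Dehydrative Friedel–Crafts alkylation: the acid ionises the doubly donor-stabilised benzhydrol, the cation is captured at the free α-position (C5) of the highly nucleophilic 2-methoxyfuran and proton loss restores the furan, while the sieves remove water so the acid-labile ketene-acetal-type furan is not hydrolysed; the stereocentre is racemic and is removed in step 4.

Step 4
Reactants: 8 2-[(2,4-dimethoxy-6-methylphenyl)(3,5-dimethoxy-2,4-dimethylphenyl)methyl]-5-methoxyfuran
Product: 11 Talarominine A, methyl 3-[3-(3,5-dihydroxy-2,4-dimethylphenyl)-6-hydroxy-4-methyl-1-benzofuran-2-yl]propanoate, via enol lactone tetraphenol 9 (not isolated), via tetraphenol keto ester 10 (not isolated)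
Conditions: BBr3 (8 equiv), CH2Cl2, −78 °C → rt, 6 h; then MeOH, 0 → 50 °C, 4 h
Reagents that add atoms: methanol, CO
Why: Proposed new method: BBr3 should cleave the ketene-acetal-type furyl methyl ether fastest (bromide demethylates the boron-activated dioxocarbenium), turning the furan into the enol lactone of a 4-oxo acid while the four aryl methyl ethers are cleaved as usual, and the HBr/MeOH formed on quench opens the enol lactone to the methyl 4-oxo ester, whose ketone is then attacked by the freed ortho phenol of ring A (hemiketal formation, then dehydration driven by aromatisation) to form the furan O–C2 bond, with only one benzofuran possible because ring C has no ortho oxygen; closest known reaction types are the Butin-type acid-induced furan ring-opening/benzofuran ring-closure of 2-(2-hydroxybenzyl)furans and the BBr3 demethylation/cyclodehydration of 2-methoxyaryl ketones.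

## Compound list

1 | 5-bromo-1,3-dimethoxy-2-methylbenzene | COc1cc(Br)cc(OC)c1C | starting material
2 | (6-bromo-2,4-dimethoxy-3-methylphenyl)lithium | [Li]c1c(Br)cc(OC)c(C)c1OC | intermediate (not isolated)
3 | 1-bromo-3,5-dimethoxy-2,4-dimethylbenzene | Cc1c(Br)cc(OC)c(C)c1OC | intermediate
4 | 2,4-dimethoxy-6-methylbenzaldehyde | COc1cc(C)c(C=O)c(OC)c1 | starting material
5 | (3,5-dimethoxy-2,4-dimethylphenyl)lithium | [Li]c1cc(OC)c(C)c(OC)c1C | intermediate (not isolated)
6 | (2,4-dimethoxy-6-methylphenyl)(3,5-dimethoxy-2,4-dimethylphenyl)methanol (racemic) | COc1cc(C)c(C(O)c2cc(OC)c(C)c(OC)c2C)c(OC)c1 | intermediate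
7 | 2-methoxyfuran | COc1ccco1 | starting material
8 | 2-[(2,4-dimethoxy-6-methylphenyl)(3,5-dimethoxy-2,4-dimethylphenyl)methyl]-5-methoxyfuran (racemic) | COc1ccc(C(c2c(C)cc(OC)cc2OC)c2cc(OC)c(C)c(OC)c2C)o1 | intermediate
9 | 5-[(2,4-dihydroxy-6-methylphenyl)(3,5-dihydroxy-2,4-dimethylphenyl)methyl]furan-2(3H)-one (racemic) | O=C1CC=C(C(c2c(C)cc(O)cc2O)c2cc(O)c(C)c(O)c2C)O1 | intermediate (not isolated)
10 | methyl 5-(2,4-dihydroxy-6-methylphenyl)-5-(3,5-dihydroxy-2,4-dimethylphenyl)-4-oxopentanoate (racemic) | COC(=O)CCC(=O)C(c1c(C)cc(O)cc1O)c1cc(O)c(C)c(O)c1C | intermediate (not isolated)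
11 | Talarominine A, methyl 3-[3-(3,5-dihydroxy-2,4-dimethylphenyl)-6-hydroxy-4-methyl-1-benzofuran-2-yl]propanoate | COC(=O)CCc1oc2cc(O)cc(C)c2c1-c1cc(O)c(C)c(O)c1C | target

## Step count and risks

Total step count: 4. Longest linear sequence: 4 steps (1 → 3 → 6 → 8 → 11).

Steps most likely to fail:

Step 4 (the proposed new step). The risks are that the intermediate lactone isomerises to the conjugated butenolide, or that the electron-rich triarylmethane-type centre fragments under BBr3/HBr before the furan is unmasked. The fallback sets out from 8 and returns at 11, using known chemistry. Compound 8 is stirred with dilute aqueous HCl in THF at rt, the ordinary hydrolysis of a 2-alkoxyfuran to a 4-oxo ester, to give methyl 5-(2,4-dimethoxy-6-methylphenyl)-5-(3,5-dimethoxy-2,4-dimethylphenyl)-4-oxopentanoate F1. This robust keto ester is then put through the established BBr3 demethylation/cyclodehydration of 2-methoxyaryl ketones (BBr3, CH2Cl2, −78 °C → rt; MeOH quench and brief warming to keep the methyl ester) to give 11.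

Step 3. 2-Methoxyfuran may polymerise or be hydrolysed by the acid and the water released, or the intermediate cation may be trapped as a butenolide instead of re-aromatising. The fallback sets out from 6 and returns at 11, and unmasks the chain by oxidation instead of hydrolysis. Compound 6 is used to alkylate parent furan (large excess, cat. Sc(OTf)3, CH2Cl2), a well-precedented benzhydrylation, giving 2-[(2,4-dimethoxy-6-methylphenyl)(3,5-dimethoxy-2,4-dimethylphenyl)methyl]furan F2. Singlet-oxygen photooxygenation with base-induced endoperoxide fragmentation (O2, rose bengal, hν, iPr2NEt, CH2Cl2, −78 °C) gives 5-[(2,4-dimethoxy-6-methylphenyl)(3,5-dimethoxy-2,4-dimethylphenyl)methyl]-5-hydroxyfuran-2(5H)-one F3, the ring tautomer of the (Z)-4-oxo-2-enoic acid. Zn in AcOH reduces the C=C to give 5-(2,4-dimethoxy-6-methylphenyl)-5-(3,5-dimethoxy-2,4-dimethylphenyl)-4-oxopentanoic acid F4. BBr3 in CH2Cl2 followed by MeOH at 50 °C (demethylation, cyclodehydration and Fischer esterification by the HBr formed) then gives 11.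

Step 1. The ortho-lithiated bromoarene may lose LiBr to a benzyne or scramble bromine before it is methylated. The fallback sets out from 1 and returns at 3, and uses electrophilic substitution instead of deprotonation. Rieche formylation of 1 (Cl2CHOMe, TiCl4, CH2Cl2, 0 °C) at the same ring position, which is ortho and para to the two methoxy groups, gives 6-bromo-2,4-dimethoxy-3-methylbenzaldehyde F5. Ionic deoxygenation of this electron-rich aldehyde (Et3SiH, CF3CO2H, rt) gives 3.

## Further compounds

F1 | step 4 | methyl 5-(2,4-dimethoxy-6-methylphenyl)-5-(3,5-dimethoxy-2,4-dimethylphenyl)-4-oxopentanoate (racemic) | COc1cc(C)c(C(C(=O)CCC(=O)OC)c2cc(OC)c(C)c(OC)c2C)c(OC)c1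
F2 | step 3 | 2-[(2,4-dimethoxy-6-methylphenyl)(3,5-dimethoxy-2,4-dimethylphenyl)methyl]furan (racemic) | COc1cc(C)c(C(c2ccco2)c2cc(OC)c(C)c(OC)c2C)c(OC)c1
F3 | step 3 | 5-[(2,4-dimethoxy-6-methylphenyl)(3,5-dimethoxy-2,4-dimethylphenyl)methyl]-5-hydroxyfuran-2(5H)-one (diastereomer mixture, racemic) | COc1cc(C)c(C(c2cc(OC)c(C)c(OC)c2C)C2(O)C=CC(=O)O2)c(OC)c1
F4 | step 3 | 5-(2,4-dimethoxy-6-methylphenyl)-5-(3,5-dimethoxy-2,4-dimethylphenyl)-4-oxopentanoic acid (racemic) | COc1cc(C)c(C(C(=O)CCC(=O)O)c2cc(OC)c(C)c(OC)c2C)c(OC)c1
F5 | step 1 | 6-bromo-2,4-dimethoxy-3-methylbenzaldehyde | O=Cc1c(Br)cc(OC)c(C)c1OC
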